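(Readings and results stem from a simulated flask for an exercise, noise included.)

Look first at what is left over: at 30.0 min the gamma run still holds 21.6 % of its L, and D besides, yet Q stands still near 22.9 %.

| flask | L | Z | remark | time |
|---|---|---|---|---|
| beta | 0.028 M | 0.020 M (fed, over 2.0 min) | run made earlier |  |
| theta | 0.044 M | 0.020 M (fed, over 2.0 min) | run made earlier |  |
| gamma | 0.020 M | 0.030 M (fed, over 2.0 min) | run made earlier |  |
| flask | 0.020 M | 0.0200 M (fed, over 2.0 min) |  | 50 min |

| run | time / min | L / % | Q / % |
|---|---|---|---|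
| beta | 2.00 | 72.4 | 2.9 |
| beta | 6.00 | 43.9 | 13.1 |
| beta | 10.0 | 31.7 | 15.2 |
| beta | 15.0 | 26.9 | 15.5 |
| beta | 25.0 | 24.0 | 15.4 |
| beta | 30.0 | 24.1 | 15.8 |
| theta | 5.00 | 49.3 | 10.9 |
| theta | 10.0 | 32.3 | 13.3 |
| theta | 15.0 | 27.0 | 13.5 |
| theta | 20.0 | 25.5 | 13.6 |
| theta | 25.0 | 25.5 | 13.1 |
| theta | 30.0 | 25.2 | 13.6 |
| gamma | 6.00 | 43.5 | 18.5 |
| gamma | 12.0 | 27.1 | 22.8 |
| gamma | 20.0 | 23.6 | 23.2 |
| gamma | 25.0 | 22.6 | 22.6 |
| gamma | 30.0 | 21.6 | 22.9 |

(readings scatter by 0.3 percentage points)

* why nothing more happens at 50 min, or that something still does (all of L has reacted / Z has run out first / forward and back rates have come level / it is still moving)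
* how much of the L has reacted by 50 min
* how much Q there is at 50 min, in percent of the L charged
* how much D there is at 50 min, in percent of the L charged

- the reaction counts as stopped when no species that holds the L changes by six tenths of a point or more over the second half of the time

D is not read, but you can take it as what L and Q leave, so at beta's last reading cD comes to 2.49 times cL. But beta's last Q reading is 0.00442 M, less than the 0.020 M of Z charged. My own reckoning assumes that Z is the limiting reagent: each bit of it either makes Q, at a rate that grows with cD, or is lost at a rate that does not.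

If cD is taken as a fixed share of the L not yet in Q, the ratio of those two rates integrates in closed form. Take ln(charged L / (charged L − cQ)) and divide it by the Z not in Q. The last readings of beta, theta and gamma give 11.0 M⁻¹, 10.4 M⁻¹ and 10.2 M⁻¹, so I carry their mean, 10.6 M⁻¹, as the pull of D on Z.

Solved for the flask by repeated substitution, the pull gives Q 16.3 %. Split at the beta ratio, the rest gives D 59.7 % and L reacted 76.0 %. Gamma, with this flask's L but more Z, reads level in Q by 20.0 min, and 50 min is later, so I expect the flask to be still by then, and on my assumption I answer that Z has run out first.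

The forecast answers otherwise: forward and back rates have come level, with L reacted 75.9 %, Q 16.2 % and D 59.7 %. It holds that “Q also plateaus while Z remains”.

The flask gives: Z has run out first, with L reacted 76.2 %, Q 16.6 % and D 59.5 %.

    D + G → Q (k = 13.0 M⁻¹ min⁻¹)
    L ⇌ D (K = 2.50, k = 0.170 min⁻¹)
    2 G → E (k = 1.10 M⁻¹ min⁻¹)
    Z → G (k = 7.20 min⁻¹)
    G → X (k = 0.360 min⁻¹)

In the flask Z stands at 0 % by 25.0 min, and Q stands at 16.6 % then and 16.6 % at 500 min. The flask's own Q gives a pull of 10.9 M⁻¹, beside the 10.6 M⁻¹ carried. On a neighbour flask, charged like this one but with 0.034 M of Z, the carried pull gives Q 26.2 %. That neighbour ends with Z at 0 % and Q at 25.0 %.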